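**Retrosynthetic overview**
1. Kanzonol X ⇐ removal of three MOM groups ⇐ twofold ortho-lithiation/prenylation of the tri-MOM isoflavan 8; both prenyl sites (C8, C3') lie between two oxygens.
2. 8 ⇐ acyclic (R)-alcohol 7 by an anodic, Ph3P-mediated dehydrative cascade: 1,2-aryl shift through a phenonium ion (inversion) and Friedel–Crafts closure. This forms C3–C1', C4–C4a and the only new ring (the dihydropyran).
3. 7 ⇐ 3-(methoxymethoxy)phenol + (R)-chlorohydrin 5 ⇐ aryl Grignard of 3 + (R)-epichlorohydrin, the sole source of chirality.
4. Both benzene rings are bought; the C3 stereocentre is relayed from the epichlorohydrin carbinol carbon.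

Assumption: 3-(methoxymethoxy)phenol (6) and (R)-epichlorohydrin (4) are bought as catalogue items; the target is the (3R)-isoflavan encoded by the SMILES.

**Step 1**
Reactants: 1, 4-bromoresorcinol; 2, chloromethyl methyl ether
Product: 3, 1-bromo-2,4-bis(methoxymethoxy)benzene
Conditions: MOMCl (2.5 equiv), i-Pr2NEt, CH2Cl2, 0 °C → rt
Reagents that add atoms: MOMCl (2), COCCl
Why: Simple phenol O-alkylation (MOM protection); the MOM groups later act as ortho-directing groups and come off without touching a prenyl alkene.

**Step 2**
Reactants: 3, 1-bromo-2,4-bis(methoxymethoxy)benzene; 4, (R)-epichlorohydrin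
Product: 5, (R)-1-[2,4-bis(methoxymethoxy)phenyl]-3-chloropropan-2-ol
Conditions: 3, Mg, THF, 40 °C; then CuI (10 mol %), 4 (0.9 equiv), THF, −40 → −10 °C; aq NH4Cl
Reagents that add atoms: (R)-epichlorohydrin (4), ClC[C@H]1CO1
Why: Copper-catalysed Grignard opening of the epoxide at its CH2 terminus (SN2); the stereocentre is not a reaction site, so (R)-4 gives (R)-5.

**Step 3**
Reactants: 5, (R)-chlorohydrin; 6, 3-(methoxymethoxy)phenol
Product: 7, (R)-1-[2,4-bis(methoxymethoxy)phenyl]-3-[3-(methoxymethoxy)phenoxy]propan-2-ol
Conditions: 6 (1.2 equiv), Cs2CO3, DMF, 70 °C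
Reagents that add atoms: 3-(methoxymethoxy)phenol (6), COCOc1cccc(O)c1
Why: Williamson etherification via in situ epoxide closure and phenoxide re-opening at the terminal carbon; direct displacement and the epoxide pathway hit the same CH2, so the carbinol configuration (R) cannot erode.

**Step 4**
Reactants: 7, (R)-alcohol
Product: 8, (R)-3-[2,4-bis(methoxymethoxy)phenyl]-7-(methoxymethoxy)chromane
Conditions: undivided cell, graphite anode/Pt cathode, constant current (5 mA cm⁻², 2.2 F mol⁻¹); Ph3P (1.3 equiv, dosed during electrolysis), 2,6-lutidine (2 equiv), n-Bu4NPF6 (0.1 M), CH2Cl2 (0.03 M), 0 °C; then 35 °C, 1 h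
Reagents that add atoms: none
Why: Proposed new method: anodic oxidation of Ph3P (about +1.0 V vs SCE, below the dialkoxyarenes at about +1.4–1.5 V) in the presence of 7 gives the alkoxyphosphonium ion, with H2 evolved at the cathode. Loss of Ph3P=O is assisted by the 2,4-dialkoxyphenyl ring (Ar1-3 participation), giving a phenonium ion with inversion at the carbinol carbon. The tethered A ring then opens it at the primary carbon through its position para to OMOM (Ar2-6 Friedel–Crafts); Ar2-5 attack at the secondary carbon is disfavoured geometrically and by the β-oxygen. The result is the pyran ring with the aryl group on C3 and stereospecific transfer of chirality (R-alcohol → 3R). Closest known reactions: substitutions of anodically generated alkoxyphosphonium ions (electrochemical Mitsunobu/Appel-type activation) and thermal phenonium 1,2-aryl shifts in deoxyfluorination or Mitsunobu reactions of β-aryl alcohols.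

**Step 5**
Reactants: 8, tri-MOM isoflavan; 9, prenyl bromide
Product: 10, (R)-3-[2,4-bis(methoxymethoxy)-3-(3-methylbut-2-enyl)phenyl]-7-(methoxymethoxy)-8-(3-methylbut-2-enyl)chromane
Conditions: n-BuLi (3.2 equiv), TMEDA, THF, 0 °C, 2 h; CuBr·SMe2 (2.5 equiv), −78 °C; 9 (4 equiv), −78 °C → rt
Reagents that add atoms: prenyl bromide (9), CC(C)=CCBr (two equivalents incorporated)
Why: Twofold directed ortho-metalation at the two doubly oxygen-flanked positions (C3' between two OMOM; C8 between the ring oxygen and OMOM), then SN2 allylation of the aryl-copper species to give the linear prenyl groups; the tertiary benzylic C3–H is not deprotonated, so the stereocentre is untouched.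

**Step 6**
Reactants: 10, diprenyl tri-MOM isoflavan
Product: 11, Kanzonol X, (R)-3-[2,4-dihydroxy-3-(3-methylbut-2-enyl)phenyl]-8-(3-methylbut-2-enyl)chroman-7-ol
Conditions: 3 M aq HCl/MeOH (1:6), 45 °C, about 2 h, quench at full conversion
Reagents that add atoms: none
Why: Acetal (MOM) solvolysis under mild, brief acid conditions that leave the prenyl groups intact; C3 has no acidic or ionisable neighbour and keeps its configuration.

**Compound list**
1 | 4-bromoresorcinol | Oc1ccc(Br)c(O)c1 | starting material
2 | chloromethyl methyl ether (MOMCl) | COCCl | starting material (reagent)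
3 | 1-bromo-2,4-bis(methoxymethoxy)benzene | COCOc1ccc(Br)c(OCOC)c1 | intermediate
4 | (R)-epichlorohydrin | ClC[C@H]1CO1 | starting material (chiral)
5 | (R)-1-[2,4-bis(methoxymethoxy)phenyl]-3-chloropropan-2-ol | COCOc1ccc(C[C@@H](O)CCl)c(OCOC)c1 | intermediate
6 | 3-(methoxymethoxy)phenol | COCOc1cccc(O)c1 | starting material
7 | (R)-1-[2,4-bis(methoxymethoxy)phenyl]-3-[3-(methoxymethoxy)phenoxy]propan-2-ol | COCOc1ccc(C[C@@H](O)COc2cccc(OCOC)c2)c(OCOC)c1 | intermediate
8 | (R)-3-[2,4-bis(methoxymethoxy)phenyl]-7-(methoxymethoxy)chromane | COCOc1ccc([C@@H]2COc3cc(OCOC)ccc3C2)c(OCOC)c1 | intermediate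
9 | prenyl bromide (1-bromo-3-methylbut-2-ene) | CC(C)=CCBr | starting material
10 | (R)-3-[2,4-bis(methoxymethoxy)-3-prenylphenyl]-7-(methoxymethoxy)-8-prenylchromane | COCOc1ccc([C@@H]2COc3c(CC=C(C)C)c(OCOC)ccc3C2)c(OCOC)c1CC=C(C)C | intermediate
11 | Kanzonol X | CC(C)=CCc1c(O)ccc([C@@H]2COc3c(ccc(O)c3CC=C(C)C)C2)c1O | target

**Totals**
Total steps: 6. Longest linear sequence: 6 (1 → 3 → 5 → 7 → 8 → 10 → 11).

**Steps most likely to fail**
1. Step 4 (proposed new cascade). Risks: unrearranged five-membered closure, participation of the ortho-OMOM oxygen, trapping of the cation by Ph3P, or anodic over-oxidation of the arenes. Fallback (known reaction types, stepwise anionic ring closure): use 2-bromo-5-(methoxymethoxy)phenol in step 3. Convert the alcohol by Appel bromination (PPh3/CBr4, anchimerically assisted 1,2-aryl shift) to the rearranged primary bromide ArB–CH(CH2Br)–CH2OAr. Close C4–C4a by Parham cycloalkylation (t-BuLi, THF, −100 °C).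
2. Step 5 (double ortho-lithiation/prenylation). Risks: incomplete dilithiation or lithiation at C6/C5'. Fallback: install the prenyl groups before fragment union. Ortho-lithiation/prenylation of 1,3-bis(methoxymethoxy)benzene gives 2-prenylresorcinol building blocks for both the aryl bromide and the phenol. The prenyl groups are then carried through steps 2–4, and the C8 prenyl also blocks the wrong ortho position in the cyclisation.
3. Step 6 (acidic MOM removal next to o-prenylphenols). Risk: acid-catalysed cyclisation to 2,2-dimethylchromans or MeOH addition to the alkenes. Fallback: change the protecting-group plan to SEM ethers throughout (equally good ortho-directors) and unmask with fluoride (TBAF/DMPU) or MgBr2·OEt2, avoiding Brønsted acid.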